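**Remarks (assumptions)**
- Atom labels follow the benzofuran numbering of the target (O1, C2, C3, C3a, C4, C5, C6, C7, C7a) and are used for the corresponding atoms of every intermediate.
- 3-Methoxybut-3-en-2-one is not assumed to be a catalogue chemical and is made in step 4.
- The (S)-configured phosphoric acid TRIP is assumed to direct the crotyl group to the si face of an aryl aldehyde; if the sense proves opposite, its antipode is used.
- C5 of compounds 13–20 (and of F1, F7, F8) is erased later and is written without configuration.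

## Structural features

The target is a 2,3-dihydrofuran ring (O1, C2, C3, C3a, C7a) fused along C3a–C7a to a six-membered carbocycle that is a cyclohexa-2,4-dienone (C6=O, C7=C7a, C3a=C4). Because O1 sits on C7a, the C6 carbonyl is a vinylogous ester, and the whole is an ortho-quinol methyl ether, a non-aromatic tautomer-locked form of a trioxygenated benzene. C5 is a fully substituted sp3 carbon carrying methoxy and allyl, between the C6 carbonyl and the sp2 carbon C4. C2 (aryl, S) and C3 (methyl, S) are adjacent and trans on the five-membered ring. C5 (R) is separated from them by the planar C3a=C4 unit, with the allyl group on the face of the C2 aryl group and the methoxy group on the face of the C3 methyl group. Fragile elements are the 6-allyl-2,4-dienone (prone to further [3,3] shifts that end in aromatic allyl ethers or allylphenols on heating or with acid), the benzylic C2–O1 bond next to an electron-rich aryl ring, and the enol ether. The real difficulty is to set the quaternary C5 relative to C2/C3 across a flat ring, where no direct substrate control can operate. The key step exploits that C3a and C5 are the two ends of the allylic triad C3a–C4=C5 and that C3a is the direct neighbour of C3. An allyl group placed on an sp3 C3a, where the C3 methyl controls its face, can be handed to C5 across that same face, and C3a becomes sp2 exactly as the target requires.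

## Logic of the disconnections

**22 ⇒ 21.** The C5–CH2 (allyl) bond is cut and the allyl terminus is reconnected to C3a (retro-Cope). In one sentence, the route is a suprafacial [3,3] shift of an allyl group from the ring-fusion carbon C3a of 21 to C5. The cut is made here because it turns the remote C5 problem into a C3a problem next to C3. The gain is that C5 needs no control element of its own and the 2,4-dienone pattern appears in the same event. The demand is that the shift uses the C4=C5 arm and not the C7a=C7 arm, and that 22 is not heated long enough to rearrange further.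

**21 ⇒ 18.** The C4=C5 double bond is removed. Its precursor 18 is a simple vinylogous ester whose α′ position is C5, so the unsaturation can be introduced regiospecifically. The demand is a dehydrogenation mild enough (room temperature) for the allyl dienone.

**18 ⇒ 16.** The C7–C7a bond and the enol-ether linkage O1–C7a are cut, which returns the ester carbonyl of 16 (C7a) and a methyl ketone (C6, C7). The six-membered ring is thus made by acylation of a ketone enolate, and O1, which was the ring oxygen of 16, closes back onto C7a. The demand is acylation of an α-quaternary ester carbonyl, which is well established for 5-oxohexanoates.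

**16 ⇒ 13.** The C3a–allyl bond is cut. The allyl group is introduced last on C3a so that it enters anti to the C3 methyl group, which is the relative configuration the key step needs. The demand is that the ketone stays masked as its silyl enol ether while the ester enolate is formed.

**13 ⇒ 8 + 10.** The C3a–C4 bond is cut (conjugate addition). Compound 10 carries C4–C7 with the C5 methoxy group and the C6 carbonyl already in place, and the silyl transfer of the forward reaction delivers the ketone masked. The demand is 1,4- over 1,2-addition.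

**8 ⇒ 6 ⇒ 4.** No C–C bond is cut; C7a is taken back from the carboxyl level to the primary alcohol of 6 and to the terminal alkene carbon of 4. The demand is anti-Markovnikov hydration and oxidation of the primary alcohol in the presence of the benzylic one.

**4 ⇒ 1 + 2.** The C2–C3 bond is cut. One catalytic crotylation sets C2 and C3 together (anti), and every later stereocenter is relayed from them. The demand is high anti and facial selectivity with an electron-rich aryl aldehyde.

**10 ⇒ 9.** Loss of methanol from a commercial ketal.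

## Other disconnections considered

**Alternative 1:** (the first that comes to mind) cut C5–OMe. The forward step is oxidative dearomatisation of the phenol (2S,3S)-5-allyl-3-methyl-2-(3,4,5-trimethoxyphenyl)-2,3-dihydrobenzofuran-6-ol A1 with PhI(OAc)2 in methanol. The chosen plan is preferred on two grounds. First, methanol is expected to attack the oxidised phenol mainly para to the oxygen, at the alkyl-substituted C3a, which gives the 3a-methoxy isomer A2 and not the ortho-quinol ether. Second, whatever attacks C5 does so on a flat intermediate in which C5 is 1,4-related to C3, so no facial preference can be expected. The hardest stereocenter would be left to chance.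

**Alternative 2:** cut C3–C3a and O1–C2 (biomimetic [3+2]). The forward step is acid-promoted cycloaddition of the phenoxonium ion generated from the quinone monoketal 2-allyl-4,4,5-trimethoxycyclohexa-2,5-dien-1-one A3 with (E)-isoelemicin A4, giving the 3a-allyl dienone A5, followed by the same [3,3] shift. This is the shortest plan. However, the cation is achiral and no dependable catalyst-controlled version of this cation/alkene union is available, so A5 would be racemic. The C3/C3a relationship, on which C5 finally depends, would be set in an endo/exo-dependent step that also leads to bicyclo[3.2.1]octane isomers. The chosen plan fixes C2/C3 by catalysis and C3a by an enolate alkylation anti to the C3 methyl group.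

**Alternative 3:** cut C5–allyl at the ortho-quinone level. The forward step is 1,2-addition of an allyl nucleophile to the C5 carbonyl of (2S,3S)-3-methyl-2-(3,4,5-trimethoxyphenyl)-2,3-dihydrobenzofuran-5,6-dione A6, giving the ortho-quinol A7, then O-methylation. Regiochemistry should be good because the C6 carbonyl is deactivated as a vinylogous ester. The plan is nonetheless less attractive: the face of C5 would have to be chosen entirely by a chiral reagent on a redox-active quinone that allyl metals readily reduce; the tertiary α-ketol A7 is prone to acyloin shift and dimerisation; and its methylation adds a step.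

Key step: step 9

## Route

**Step 1**
Reactants: 1 3,4,5-trimethoxybenzaldehyde; 2 (E)-crotylboronic acid pinacol ester
Product: 4 (1S,2S)-2-methyl-1-(3,4,5-trimethoxyphenyl)but-3-en-1-ol, via O-pinacolboryl ether 3 (not isolated)
Conditions: (S)-TRIP (5 mol %), PhMe, 4 Å MS, −30 °C; aq. NaHCO3 work-up
Reagents that add atoms: none
Why: Chiral-phosphoric-acid-catalysed crotylboration; the (E)-crotylboronate reacts through a closed chair transition state with the aryl group equatorial, which fixes the anti C2/C3 relationship, while the acid (hydrogen-bonded to a boronate oxygen and the formyl C–H) selects the si face of the aldehyde and so sets (1S,2S).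

**Step 2**
Reactants: 4 (1S,2S)-2-methyl-1-(3,4,5-trimethoxyphenyl)but-3-en-1-ol
Product: 6 (1S,2S)-2-methyl-1-(3,4,5-trimethoxyphenyl)butane-1,4-diol, via alkyl-9-BBN adduct 5 (not isolated)
Conditions: 9-BBN (1.3 equiv), THF, 0 °C → rt; then NaOH, H2O2, 0 °C → rt
Reagents that add atoms: hydrogen peroxide, OO
Why: Hydroboration–oxidation; 9-BBN places boron on the terminal carbon of the monosubstituted alkene and the oxidative work-up replaces it by OH, and neither existing stereocenter is touched.

**Step 3**
Reactants: 6 (1S,2S)-2-methyl-1-(3,4,5-trimethoxyphenyl)butane-1,4-diol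
Product: 8 (4S,5S)-4-methyl-5-(3,4,5-trimethoxyphenyl)dihydrofuran-2(3H)-one, via lactol 7 (not isolated)
Conditions: TEMPO (10 mol %), PhI(OAc)2 (2.5 equiv), CH2Cl2, rt
Reagents that add atoms: none
Why: Oxoammonium-mediated oxidative lactonisation of a 1,4-diol; the primary alcohol is oxidised much faster than the hindered benzylic one, the hydroxy aldehyde closes to lactol 7 and a second oxidation gives the γ-lactone, with C2 and C3 not epimerisable under these neutral conditions.

**Step 4**
Reactants: 9 3,3-dimethoxybutan-2-one
Product: 10 3-methoxybut-3-en-2-one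
Conditions: KHSO4 (cat.), neat, 140 °C, MeOH removed through a column; then distillation
Reagents that add atoms: none
Why: Acid-catalysed loss of methanol from a dimethyl ketal to its methyl enol ether, driven by continuous removal of methanol; only the C4 methyl can supply the hydrogen.

**Step 5**
Reactants: 8 (4S,5S)-4-methyl-5-(3,4,5-trimethoxyphenyl)dihydrofuran-2(3H)-one; 10 3-methoxybut-3-en-2-one
Product: 13 (3S,4S,5S)-3-[2-methoxy-3-(trimethylsilyloxy)but-2-en-1-yl]-4-methyl-5-(3,4,5-trimethoxyphenyl)dihydrofuran-2(3H)-one, via lithium enolate 11 (not isolated), via ketene silyl acetal 12 (not isolated)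
Conditions: LiN(iPr)2 (LDA, 1.05 equiv), THF, −78 °C; Me3SiCl, −78 → 0 °C; solvent exchange to CH2Cl2 (LiCl filtered off); 10 (1.2 equiv), Me3SiOTf (5 mol %), −78 °C; Et3N, non-aqueous work-up
Reagents that add atoms: chlorotrimethylsilane, C[Si](C)(C)Cl
Why: Mukaiyama–Michael addition with silyl transfer; the Me3SiOTf-activated α-methoxy enone accepts the ketene silyl acetal at its unsubstituted β-carbon (C4) and the silyl group ends on the new enolate oxygen, so the methyl ketone emerges already masked as a regiodefined enol ether. The configuration formed at C3a does not matter because that carbon is planarised again in step 6.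

**Step 6**
Reactants: 13 (3S,4S,5S)-3-[2-methoxy-3-(trimethylsilyloxy)but-2-en-1-yl]-4-methyl-5-(3,4,5-trimethoxyphenyl)dihydrofuran-2(3H)-one
Product: 16 (3R,4S,5S)-3-allyl-3-(2-methoxy-3-oxobutyl)-4-methyl-5-(3,4,5-trimethoxyphenyl)dihydrofuran-2(3H)-one, via lithium enolate 14 (not isolated), via allylated silyl enol ether 15 (not isolated)
Conditions: LiN(iPr)2 (LDA, 1.1 equiv), THF, −78 °C; allyl bromide (1.5 equiv), DMPU, −78 → −30 °C; then 1 M HCl, THF, 0 °C
Reagents that add atoms: allyl bromide, C=CCBr
Why: Alkylation of a lactone lithium enolate; the silyl enol ether is inert to the amide base so only the lactone α-hydrogen is removed, and allyl bromide attacks the planar enolate on the face anti to the adjacent C3 methyl group, which puts allyl trans to methyl (on the aryl face) and sets the quaternary C3a. The acidic work-up releases the methyl ketone.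

**Step 7**
Reactants: 16 (3R,4S,5S)-3-allyl-3-(2-methoxy-3-oxobutyl)-4-methyl-5-(3,4,5-trimethoxyphenyl)dihydrofuran-2(3H)-one
Product: 18 (2S,3S,3aR)-3a-allyl-5-methoxy-3-methyl-2-(3,4,5-trimethoxyphenyl)-3,3a,4,5-tetrahydrobenzofuran-6(2H)-one, via hydroxy dione 17 (not isolated)
Conditions: KOtBu (2.2 equiv), THF, 0 °C → rt; AcOH (2.2 equiv); then TsOH·H2O (5 mol %), PhMe, 4 Å MS, rt → 40 °C
Reagents that add atoms: none
Why: Intramolecular Claisen (Dieckmann-type) condensation of a 5-oxohexanoate unit; only the methyl-side enolate (C7) can reach the ester carbonyl C7a through a six-membered transition state, and the 1,3-dione enolate is the thermodynamic sink. After neutralisation the freed C2 hydroxyl adds to the nearby C7a carbonyl (five-membered hemiketal) and dehydrates to the vinylogous ester; the quaternary C3a cannot epimerise.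

**Step 8**
Reactants: 18 (2S,3S,3aR)-3a-allyl-5-methoxy-3-methyl-2-(3,4,5-trimethoxyphenyl)-3,3a,4,5-tetrahydrobenzofuran-6(2H)-one
Product: 21 (2S,3S,3aS)-3a-allyl-5-methoxy-3-methyl-2-(3,4,5-trimethoxyphenyl)-3,3a-dihydrobenzofuran-6(2H)-one, via lithium dienolate 19 (not isolated), via silyl dienol ether 20 (not isolated)
Conditions: LiN(iPr)2 (LDA, 1.1 equiv), THF, −78 °C; Me3SiCl; then Pd(OAc)2 (1.05 equiv), MeCN, rt
Reagents that add atoms: none
Why: Saegusa–Ito oxidation; a vinylogous ester is deprotonated kinetically at the α′ carbon (C5), the silyl dienol ether is palladated there and β-hydride elimination can only use a C4 hydrogen, giving C4=C5 at room temperature. The C5 centre of 18 disappears, and since C3a bears no hydrogen 21 cannot aromatise; the change of the C3a descriptor from R to S is only a change in CIP priorities.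

**Step 9**
Reactants: 21 (2S,3S,3aS)-3a-allyl-5-methoxy-3-methyl-2-(3,4,5-trimethoxyphenyl)-3,3a-dihydrobenzofuran-6(2H)-one
Product: 22 (2S,3S,5R)-5-allyl-5-methoxy-3-methyl-2-(3,4,5-trimethoxyphenyl)-3,5-dihydrobenzofuran-6(2H)-one
Conditions: PhMe (0.01 M, degassed), BHT (trace), 100–110 °C, sealed, dark; stopped before full conversion, recovered 21 recycled
Reagents that add atoms: none
Why: Concerted [3,3]-sigmatropic (Cope) shift: the C3a–CH2 bond breaks while the allyl terminus bonds to C5 through a six-membered array made of the allyl group and the ring segment C3a–C4=C5, leaving C3a=C4 behind. The closest known reaction type is the thermal allyl shift of 4-allylcyclohexa-2,5-dienones to 6-allylcyclohexa-2,4-dienones (the Cope stage of the para-Claisen manifold run in reverse), which is also the accepted biogenetic link between 3a-allyl and 5-allyl hydrobenzofuranoid neolignans and is fast near 100 °C because the ring part of the transition state gains phenoxyl-like aromatic character. No ring is closed. The only new stereocenter, C5, is dictated by C3a: the allyl group can migrate only across the ring face it already occupies, so the allyl on the aryl-bearing face of 21 becomes the 5R allyl of 22 and the methoxy group is left on the methyl-bearing face. Regioselectivity between the two enone arms is needed: migration through C4=C5 keeps the push–pull system O1–C7a=C7–C6=O intact and extends it, whereas migration through C7a=C7 would interrupt that conjugation in the transition state, and C5 carries the methoxy/acyl pair that stabilises the forming bond. The position of equilibrium should favour 22 because the congested, fully carbon-substituted C3a next to C3 becomes planar and a cross-conjugated dienone becomes a linearly conjugated 3-alkoxydienone. Chemoselectivity against a second [3,3] shift of 22 to the aromatic 6-allyloxy ether is secured by the lowest effective temperature, high dilution and partial conversion.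

## Compound list

1 | 3,4,5-trimethoxybenzaldehyde | O=Cc1cc(OC)c(OC)c(OC)c1 | starting material
2 | (E)-crotylboronic acid pinacol ester | C/C=C/CB1OC(C)(C)C(C)(C)O1 | starting material
3 | 4,4,5,5-tetramethyl-2-{[(1S,2S)-2-methyl-1-(3,4,5-trimethoxyphenyl)but-3-en-1-yl]oxy}-1,3,2-dioxaborolane | C=C[C@H](C)[C@H](OB1OC(C)(C)C(C)(C)O1)c1cc(OC)c(OC)c(OC)c1 | intermediate
4 | (1S,2S)-2-methyl-1-(3,4,5-trimethoxyphenyl)but-3-en-1-ol | C=C[C@H](C)[C@H](O)c1cc(OC)c(OC)c(OC)c1 | intermediate
5 | (1S,2S)-4-(9-borabicyclo[3.3.1]nonan-9-yl)-2-methyl-1-(3,4,5-trimethoxyphenyl)butan-1-ol | C1CC2CCCC(C1)B2CC[C@H](C)[C@H](O)c1cc(OC)c(OC)c(OC)c1 | intermediate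
6 | (1S,2S)-2-methyl-1-(3,4,5-trimethoxyphenyl)butane-1,4-diol | OCC[C@H](C)[C@H](O)c1cc(OC)c(OC)c(OC)c1 | intermediate
7 | (4S,5S)-4-methyl-5-(3,4,5-trimethoxyphenyl)tetrahydrofuran-2-ol (both anomers) | OC1C[C@H](C)[C@@H](c2cc(OC)c(OC)c(OC)c2)O1 | intermediate
8 | (4S,5S)-4-methyl-5-(3,4,5-trimethoxyphenyl)dihydrofuran-2(3H)-one | O=C1C[C@H](C)[C@@H](c2cc(OC)c(OC)c(OC)c2)O1 | intermediate
9 | 3,3-dimethoxybutan-2-one | CC(=O)C(C)(OC)OC | starting material
10 | 3-methoxybut-3-en-2-one | C=C(OC)C(C)=O | intermediate
11 | lithium (4S,5S)-4-methyl-5-(3,4,5-trimethoxyphenyl)-4,5-dihydrofuran-2-olate | [Li]OC1=C[C@H](C)[C@@H](c2cc(OC)c(OC)c(OC)c2)O1 | intermediate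
12 | trimethyl{[(4S,5S)-4-methyl-5-(3,4,5-trimethoxyphenyl)-4,5-dihydrofuran-2-yl]oxy}silane | C[Si](C)(C)OC1=C[C@H](C)[C@@H](c2cc(OC)c(OC)c(OC)c2)O1 | intermediate
13 | (3S,4S,5S)-3-[2-methoxy-3-(trimethylsilyloxy)but-2-en-1-yl]-4-methyl-5-(3,4,5-trimethoxyphenyl)dihydrofuran-2(3H)-one | O=C1O[C@H](c2cc(OC)c(OC)c(OC)c2)[C@@H](C)[C@@H]1CC(OC)=C(C)O[Si](C)(C)C | intermediate
14 | lithium enolate of 13 (lithium 3-[2-methoxy-3-(trimethylsilyloxy)but-2-en-1-yl]-(4S,5S)-4-methyl-5-(3,4,5-trimethoxyphenyl)-4,5-dihydrofuran-2-olate) | [Li]OC1=C(CC(OC)=C(C)O[Si](C)(C)C)[C@H](C)[C@@H](c2cc(OC)c(OC)c(OC)c2)O1 | intermediate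
15 | (3R,4S,5S)-3-allyl-3-[2-methoxy-3-(trimethylsilyloxy)but-2-en-1-yl]-4-methyl-5-(3,4,5-trimethoxyphenyl)dihydrofuran-2(3H)-one | O=C1O[C@H](c2cc(OC)c(OC)c(OC)c2)[C@@H](C)[C@@]1(CC=C)CC(OC)=C(C)O[Si](C)(C)C | intermediate
16 | (3R,4S,5S)-3-allyl-3-(2-methoxy-3-oxobutyl)-4-methyl-5-(3,4,5-trimethoxyphenyl)dihydrofuran-2(3H)-one | O=C1O[C@H](c2cc(OC)c(OC)c(OC)c2)[C@@H](C)[C@@]1(CC=C)CC(OC)C(C)=O | intermediate
17 | (4R)-4-allyl-4-[(1S,2S)-1-hydroxy-1-(3,4,5-trimethoxyphenyl)propan-2-yl]-6-methoxycyclohexane-1,3-dione | C=CC[C@@]1(CC(OC)C(=O)CC1=O)[C@H](C)[C@H](O)c2cc(OC)c(OC)c(OC)c2 | intermediate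
18 | (2S,3S,3aR)-3a-allyl-5-methoxy-3-methyl-2-(3,4,5-trimethoxyphenyl)-3,3a,4,5-tetrahydrobenzofuran-6(2H)-one | C=CC[C@]12CC(OC)C(=O)C=C1O[C@H](c3cc(OC)c(OC)c(OC)c3)[C@H]2C | intermediate
19 | lithium (2S,3S,3aR)-3a-allyl-5-methoxy-3-methyl-2-(3,4,5-trimethoxyphenyl)-2,3,3a,4-tetrahydrobenzofuran-6-olate | C=CC[C@]12CC(OC)=C(O[Li])C=C1O[C@H](c3cc(OC)c(OC)c(OC)c3)[C@H]2C | intermediate
20 | (2S,3S,3aR)-3a-allyl-5-methoxy-3-methyl-2-(3,4,5-trimethoxyphenyl)-6-(trimethylsilyloxy)-2,3,3a,4-tetrahydrobenzofuran | C=CC[C@]12CC(OC)=C(O[Si](C)(C)C)C=C1O[C@H](c3cc(OC)c(OC)c(OC)c3)[C@H]2C | intermediate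
21 | (2S,3S,3aS)-3a-allyl-5-methoxy-3-methyl-2-(3,4,5-trimethoxyphenyl)-3,3a-dihydrobenzofuran-6(2H)-one | C=CC[C@]12C=C(OC)C(=O)C=C1O[C@H](c3cc(OC)c(OC)c(OC)c3)[C@H]2C | intermediate
22 | (2S,3S,5R)-5-allyl-5-methoxy-3-methyl-2-(3,4,5-trimethoxyphenyl)-3,5-dihydrobenzofuran-6(2H)-one | C=CC[C@@]1(OC)C=C2C(=CC1=O)O[C@H](c1cc(OC)c(OC)c(OC)c1)[C@H]2C | target

## Step count and least certain steps

Total step count: 9. Longest linear sequence: 8 (steps 1–3 and 5–9; step 4 prepares the Michael acceptor 10).

**Step 9 (key step).** Most likely to go wrong is loss of material into aromatic products. This can happen by migration of the allyl group through the other enone arm (C7a=C7) followed by enolisation, or by a second [3,3] shift of 22 to the 6-allyloxy arene. Both are driven by aromatisation, and the window between the first and second shift may be narrow; an equilibrium that does not lie fully on the side of 22 is the lesser concern. The fallback avoids the sigmatropic relay, sets out from 13 and returns at 22. Treatment of 13 with KOtBu (which cleaves the silyl enol ether to the enolate and effects the Claisen condensation) and then TsOH should give (2S,3S,3aS)-5-methoxy-3-methyl-2-(3,4,5-trimethoxyphenyl)-3,3a,4,5-tetrahydrobenzofuran-6(2H)-one F1. Its α′-enolate (LDA) is allylated at C5 with allyl bromide to (2S,3S,3aS,5R)-5-allyl-5-methoxy-3-methyl-2-(3,4,5-trimethoxyphenyl)-3,3a,4,5-tetrahydrobenzofuran-6(2H)-one F2; only modest control from the C3a hydrogen is expected, so the C5 epimers would be separated. Me3SiOTf/Et3N then gives the extended silyl dienol ether (2S,3S,5R)-5-allyl-5-methoxy-3-methyl-2-(3,4,5-trimethoxyphenyl)-6-(trimethylsilyloxy)-2,3,4,5-tetrahydrobenzofuran F3, and DDQ (CH2Cl2, 0 °C) dehydrogenates it across C3a–C4, in the manner of the dienol-ether route to linear dienones, to 22.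

**Step 5.** Most likely to go wrong is 1,2-addition to the ketone carbonyl or acid-induced oligomerisation of the α-methoxy enone outrunning conjugate addition. The fallback builds the side chain from an aldehyde instead, sets out from 8 and returns at 16. Formylation (NaH, HCO2Et) gives (4S,5S)-3-(hydroxymethylene)-4-methyl-5-(3,4,5-trimethoxyphenyl)dihydrofuran-2(3H)-one F4. Tsuji–Trost C-allylation of this soft enolate (Pd(PPh3)4, allyl methyl carbonate), anti to the C3 methyl group, gives (3S,4S,5S)-3-allyl-4-methyl-2-oxo-5-(3,4,5-trimethoxyphenyl)tetrahydrofuran-3-carbaldehyde F5. Horner–Wadsworth–Emmons reaction with dimethyl (1-methoxy-2-oxopropyl)phosphonate gives (3S,4S,5S)-3-allyl-3-(2-methoxy-3-oxobut-1-en-1-yl)-4-methyl-5-(3,4,5-trimethoxyphenyl)dihydrofuran-2(3H)-one F6, and conjugate reduction with [(Ph3P)CuH]6 returns 16.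

**Step 6.** Most likely to go wrong is sluggish or incompletely face-selective C-alkylation at the fully substituted enolate carbon, with proton transfer or O-allylation taking over. The fallback replaces the ionic alkylation by a radical one, sets out from 13 and returns at 16. The lithium enolate of 13 is trapped with PhSeSePh to give (4R,5S)-3-[2-methoxy-3-(trimethylsilyloxy)but-2-en-1-yl]-4-methyl-3-(phenylselanyl)-5-(3,4,5-trimethoxyphenyl)dihydrofuran-2(3H)-one F7. Keck allylation (Bu3SnCH2CH=CH2, AIBN, PhH, 80 °C) of the derived planar α-acyl radical, again anti to the C3 methyl group, gives 15, and the same acidic work-up gives 16.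

**Step 8.** Most likely to go wrong is coordination of divalent palladium to the terminal alkene, slowing β-hydride elimination, or desilylation back to 18. The fallback uses a selenoxide elimination, sets out from 18 and returns at 21. The α′-enolate of 18 (LDA) is selenenylated with PhSeBr to (2S,3S,3aR)-3a-allyl-5-methoxy-3-methyl-5-(phenylselanyl)-2-(3,4,5-trimethoxyphenyl)-3,3a,4,5-tetrahydrobenzofuran-6(2H)-one F8. Oxidation (H2O2, pyridine, CH2Cl2, 0 °C) and syn-elimination toward C4, the only carbon with a β-hydrogen, give 21.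

## Further compounds

F1 | step 9 | (2S,3S,3aS)-5-methoxy-3-methyl-2-(3,4,5-trimethoxyphenyl)-3,3a,4,5-tetrahydrobenzofuran-6(2H)-one | COC1C[C@@H]2C(=CC1=O)O[C@H](c3cc(OC)c(OC)c(OC)c3)[C@H]2C
F2 | step 9 | (2S,3S,3aS,5R)-5-allyl-5-methoxy-3-methyl-2-(3,4,5-trimethoxyphenyl)-3,3a,4,5-tetrahydrobenzofuran-6(2H)-one | C=CC[C@@]1(OC)C[C@@H]2C(=CC1=O)O[C@H](c3cc(OC)c(OC)c(OC)c3)[C@H]2C
F3 | step 9 | (2S,3S,5R)-5-allyl-5-methoxy-3-methyl-2-(3,4,5-trimethoxyphenyl)-6-(trimethylsilyloxy)-2,3,4,5-tetrahydrobenzofuran | C=CC[C@@]1(OC)CC2=C(C=C1O[Si](C)(C)C)O[C@H](c3cc(OC)c(OC)c(OC)c3)[C@H]2C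
F4 | step 5 | (4S,5S)-3-(hydroxymethylene)-4-methyl-5-(3,4,5-trimethoxyphenyl)dihydrofuran-2(3H)-one | O=C1O[C@H](c2cc(OC)c(OC)c(OC)c2)[C@@H](C)C1=CO
F5 | step 5 | (3S,4S,5S)-3-allyl-4-methyl-2-oxo-5-(3,4,5-trimethoxyphenyl)tetrahydrofuran-3-carbaldehyde | O=C1O[C@H](c2cc(OC)c(OC)c(OC)c2)[C@@H](C)[C@@]1(CC=C)C=O
F6 | step 5 | (3S,4S,5S)-3-allyl-3-(2-methoxy-3-oxobut-1-en-1-yl)-4-methyl-5-(3,4,5-trimethoxyphenyl)dihydrofuran-2(3H)-one | O=C1O[C@H](c2cc(OC)c(OC)c(OC)c2)[C@@H](C)[C@@]1(CC=C)C=C(OC)C(C)=O
F7 | step 6 | (4R,5S)-3-[2-methoxy-3-(trimethylsilyloxy)but-2-en-1-yl]-4-methyl-3-(phenylselanyl)-5-(3,4,5-trimethoxyphenyl)dihydrofuran-2(3H)-one | O=C1O[C@H](c2cc(OC)c(OC)c(OC)c2)[C@@H](C)C1(CC(OC)=C(C)O[Si](C)(C)C)[Se]c3ccccc3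
F8 | step 8 | (2S,3S,3aR)-3a-allyl-5-methoxy-3-methyl-5-(phenylselanyl)-2-(3,4,5-trimethoxyphenyl)-3,3a,4,5-tetrahydrobenzofuran-6(2H)-one | C=CC[C@]12CC(OC)([Se]c3ccccc3)C(=O)C=C1O[C@H](c4cc(OC)c(OC)c(OC)c4)[C@H]2C
A1 | alternative 1 | (2S,3S)-5-allyl-3-methyl-2-(3,4,5-trimethoxyphenyl)-2,3-dihydrobenzofuran-6-ol | C=CCc1cc2c(cc1O)O[C@H](c3cc(OC)c(OC)c(OC)c3)[C@H]2C
A2 | alternative 1 | (2S,3R)-5-allyl-3a-methoxy-3-methyl-2-(3,4,5-trimethoxyphenyl)-3,3a-dihydrobenzofuran-6(2H)-one (either C3a epimer) | C=CCC1=CC2(OC)C(=CC1=O)O[C@H](c3cc(OC)c(OC)c(OC)c3)[C@H]2C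
A3 | alternative 2 | 2-allyl-4,4,5-trimethoxycyclohexa-2,5-dien-1-one | C=CCC1=CC(OC)(OC)C(OC)=CC1=O
A4 | alternative 2 | (E)-isoelemicin, 1,2,3-trimethoxy-5-[(E)-prop-1-en-1-yl]benzene | C/C=C/c1cc(OC)c(OC)c(OC)c1
A5 | alternative 2 | racemic 3a-allyl-5-methoxy-3-methyl-2-(3,4,5-trimethoxyphenyl)-3,3a-dihydrobenzofuran-6(2H)-one (relative configuration of 21, one enantiomer drawn) | C=CC[C@]12C=C(OC)C(=O)C=C1O[C@H](c3cc(OC)c(OC)c(OC)c3)[C@H]2C
A6 | alternative 3 | (2S,3S)-3-methyl-2-(3,4,5-trimethoxyphenyl)-2,3-dihydrobenzofuran-5,6-dione | O=C1C=C2C(=CC1=O)O[C@H](c3cc(OC)c(OC)c(OC)c3)[C@H]2C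
A7 | alternative 3 | (2S,3S,5R)-5-allyl-5-hydroxy-3-methyl-2-(3,4,5-trimethoxyphenyl)-3,5-dihydrobenzofuran-6(2H)-one | C=CC[C@@]1(O)C=C2C(=CC1=O)O[C@H](c3cc(OC)c(OC)c(OC)c3)[C@H]2C
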